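**Plan**
1. Retrosynthesis: the C8 ester, the C14 aldehyde and the C15 alcohol are adjusted last. The fused α-methylene-γ-butyrolactone is then cut at C11–C12 and C6–C7 (plus the lactone C–O bond) to CO2, a terminal allene C7=C11=C13 and an enal carbonyl C6, all in one open chain (23).
2. Enabling feature: the exo-methylene carbon C11 sits between the lactone carbonyl C12 and C7 of the C6–C7 ring-fusion bond. This is the pattern left by an allene that is carboxylated at its central carbon and allylated at C7. The two ring-cis trisubstituted olefins C1=C10 and C4=C5 pre-fold the chain for closure of the ten-membered ring.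
3. Chain 23 is cut at C1=C10 (Horner–Wadsworth–Emmons) into a west phosphono-lactone (C7–C10, C14, alkyne as allene precursor) and an east aldehyde (C1–C6, C15).
4. Forward: two fragments, olefination, lactone reduction and silylation, allene formation, enal formation; step 16 then closes the ten-membered carbocycle (C6–C7) and, on acid work-up, the lactone ring; finally C8 acylation, C14 oxidation and C15 release.
5. Stereochemistry: C8 from Noyori transfer hydrogenation; C6 and C7 in step 16 under control of C8 and a chair transition state; C4=C5 from trans-hydroalumination/iodination and a stereoretentive Heck reaction; C1=C10 from E-selective olefination.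

Key step: step 16

Remark: positions carry germacranolide numbers (C12 lactone carbonyl, C13 exo-methylene, C14 aldehyde carbon, C15 hydroxymethyl carbon). The target is read as 6R,7S,8R: H-6 and H-7 cis (cis-fused lactone), the C8 oxygen on the ring face opposite to C11, and both ring olefins with their ring bonds cis (CIP E). TMS = trimethylsilyl, TBS = tert-butyldimethylsilyl, TBDPS = tert-butyldiphenylsilyl, PMB = 4-methoxybenzyl.

**Route**

Step 1
Reactants: 1 methyl 4-chloro-4-oxobutanoate; 2 bis(trimethylsilyl)acetylene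
Product: 3 methyl 4-oxo-6-(trimethylsilyl)hex-5-ynoate
Conditions: AlCl3, CH2Cl2, 0 °C
Reagents that add atoms: none
Why: Friedel–Crafts-type acylation of the bis-silyl alkyne (ipso-desilylation by the AlCl3-activated acid chloride) should stop at the mono-ynone because the product alkyne is deactivated, and the methyl ester is inert.

Step 2
Reactants: 3 methyl 4-oxo-6-(trimethylsilyl)hex-5-ynoate
Product: 5 (R)-5-((trimethylsilyl)ethynyl)dihydrofuran-2(3H)-one, via hydroxy ester 4 (not isolated)
Conditions: RuCl[(R,R)-TsDPEN](p-cymene) (1 mol %), HCO2H/Et3N (5:2), rt; then TsOH·H2O (cat.), CH2Cl2, rt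
Reagents that add atoms: none
Why: Noyori asymmetric transfer hydrogenation of the alkynyl ketone, in which the (R,R)-configured ruthenium hydride–amine complex distinguishes the alkynyl π-substituent from the alkyl chain, should set C8 as R, and the γ-hydroxy ester then lactonises under acid catalysis.

Step 3
Reactants: 5 (R)-5-((trimethylsilyl)ethynyl)dihydrofuran-2(3H)-one
Product: 7 diethyl [(5R)-2-oxo-5-((trimethylsilyl)ethynyl)tetrahydrofuran-3-yl]phosphonate (mixture at C3), via enol phosphate 6 (not isolated)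
Conditions: LiN(iPr)2 (1.1 equiv), THF, −78 °C; ClP(O)(OEt)2; then LiN(iPr)2 (2.2 equiv), −78 → 0 °C; AcOH quench
Reagents that add atoms: diethyl chlorophosphate, CCOP(=O)(Cl)OCC
Why: O-phosphorylation of the lactone enolate followed by base-induced 1,3-shift of phosphorus from O to C (vinyl phosphate–phosphonate rearrangement) should give the olefination reagent without touching C8 or the silylalkyne.

Step 4
Reactants: 8 2-butyne-1,4-diol
Product: 9 4-((4-methoxybenzyl)oxy)but-2-yn-1-ol
Conditions: NaH (1 equiv), 8 (3 equiv), PMBCl, Bu4NI (cat.), THF/DMF, 0 °C → rt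
Reagents that add atoms: 4-methoxybenzyl chloride, COc1ccc(CCl)cc1
Why: Williamson etherification with the diol in excess should give the mono-ether statistically, so that the C15 oxygen carries the group that is removed last.

Step 5
Reactants: 9 4-((4-methoxybenzyl)oxy)but-2-yn-1-ol
Product: 11 (Z)-3-iodo-4-((4-methoxybenzyl)oxy)but-2-en-1-ol, via cyclic alkenylalanate 10 (not isolated)
Conditions: NaAlH2(OCH2CH2OMe)2 (1.5 equiv), THF, 0 °C → rt; then iodine, THF, −78 → 0 °C
Reagents that add atoms: iodine, [I][I]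
Why: hydroxyl-directed trans-hydroalumination places aluminium at C4 cis to C6 in a five-membered alanate, and iodinolysis with retention should give the Z-iodide that fixes the C4=C5 geometry.

Step 6
Reactants: 11 (Z)-3-iodo-4-((4-methoxybenzyl)oxy)but-2-en-1-ol
Product: 12 (Z)-tert-butyl((3-iodo-4-((4-methoxybenzyl)oxy)but-2-en-1-yl)oxy)dimethylsilane
Conditions: TBSCl, imidazole, CH2Cl2, 0 °C → rt
Reagents that add atoms: tert-butyldimethylsilyl chloride, CC(C)(C)[Si](C)(C)Cl
Why: standard silylation of the primary allylic C6 alcohol, chosen so that this ether can later be cleaved before the secondary TBS and the TBDPS ethers.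

Step 7
Reactants: 12 (Z)-tert-butyl((3-iodo-4-((4-methoxybenzyl)oxy)but-2-en-1-yl)oxy)dimethylsilane; 13 allyl alcohol
Product: 14 (E)-6-((tert-butyldimethylsilyl)oxy)-4-(((4-methoxybenzyl)oxy)methyl)hex-4-enal
Conditions: Pd(OAc)2 (5 mol %), Bu4NCl, NaHCO3, DMF, rt → 40 °C
Reagents that add atoms: none
Why: Heck reaction of the vinyl iodide with allyl alcohol under ligand-free phase-transfer conditions, in which carbopalladation at the terminal carbon and β-hydride elimination toward the carbinol should give the 4-enal directly with retention of the iodoalkene geometry (C3 cis to C6).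

Step 8
Reactants: 7 diethyl [(5R)-2-oxo-5-((trimethylsilyl)ethynyl)tetrahydrofuran-3-yl]phosphonate; 14 (E)-6-((tert-butyldimethylsilyl)oxy)-4-(((4-methoxybenzyl)oxy)methyl)hex-4-enal
Product: 15 (R,E)-3-[(E)-6-((tert-butyldimethylsilyl)oxy)-4-(((4-methoxybenzyl)oxy)methyl)hex-4-en-1-ylidene]-5-((trimethylsilyl)ethynyl)dihydrofuran-2(3H)-one
Conditions: NaH, THF, 0 °C; then 14, 0 °C → rt
Reagents that add atoms: none
Why: Horner–Wadsworth–Emmons olefination of the α-phosphono lactone should favour the E-alkylidene lactone (chain anti to the carbonyl, C2 cis to C9), which corresponds to the ring-cis C1=C10 olefin of the target.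

Step 9
Reactants: 15 the alkylidene lactone
Product: 16 (2E,6E)-8-((tert-butyldimethylsilyl)oxy)-2-[(R)-2-hydroxy-4-(trimethylsilyl)but-3-yn-1-yl]-6-(((4-methoxybenzyl)oxy)methyl)octa-2,6-dien-1-ol
Conditions: iBu2AlH (4 equiv), CH2Cl2, −78 → 0 °C
Reagents that add atoms: none
Why: 1,2-reduction of the unsaturated lactone by iBu2AlH should give the primary allylic alcohol (C14) and the secondary alcohol (C8) without conjugate reduction or hydroalumination of the alkyne at low temperature.

Step 10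
Reactants: 16 the diol
Product: 17 (3R,5E,9E)-11-(TBSO)-5-((TBDPSO)methyl)-9-((PMBO)methyl)-1-(trimethylsilyl)undeca-5,9-dien-1-yn-3-ol
Conditions: TBDPSCl (1.05 equiv), imidazole, CH2Cl2, 0 °C
Reagents that add atoms: tert-butyldiphenylsilyl chloride, CC(C)(C)[Si](Cl)(c1ccccc1)c1ccccc1
Why: steric differentiation in silylation, since the bulky silyl chloride should react only with the primary allylic C14 hydroxyl.

Step 11
Reactants: 17 the C14 TBDPS ether
Product: 18 (3R,5E,9E)-3,11-bis(TBSO)-5-((TBDPSO)methyl)-9-((PMBO)methyl)-1-(trimethylsilyl)undeca-5,9-dien-1-yne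
Conditions: TBSOTf, 2,6-lutidine, CH2Cl2, −78 °C
Reagents that add atoms: tert-butyldimethylsilyl triflate, CC(C)(C)[Si](C)(C)OS(=O)(=O)C(F)(F)F
Why: silyl triflate silylation of the secondary propargylic alcohol, whose silyl ether later blocks lactonisation to the 8,12-olide in the key step.

Step 12
Reactants: 18 the silylalkyne
Product: 19 (3R,5E,9E)-3,11-bis(TBSO)-5-((TBDPSO)methyl)-9-((PMBO)methyl)undeca-5,9-dien-1-yne
Conditions: K2CO3 (0.2 equiv), MeOH, rt
Reagents that add atoms: none
Why: base-catalysed methanolysis of the C(sp)–Si bond (protodesilylation), to which the O-silyl ethers should be stable.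

Step 13
Reactants: 19 the terminal alkyne
Product: 21 (4R,6E,10E)-4,12-bis(TBSO)-6-((TBDPSO)methyl)-10-((PMBO)methyl)dodeca-1,2,6,10-tetraene, via propargylic amine 20 (not isolated)
Conditions: CuI (0.5 equiv), Cy2NH (1.8 equiv), (CH2O)n (2.5 equiv), 1,4-dioxane, reflux
Reagents that add atoms: paraformaldehyde (as formaldehyde), C=O
Why: Crabbé homologation, in which a copper-mediated Mannich reaction is followed by 1,5-hydride transfer from the amine α-C–H with loss of the imine, should convert the terminal alkyne into the terminal allene, adding C13 and leaving C8 untouched.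

Step 14
Reactants: 21 the allene
Product: 22 (2E,6E,9R)-9-(TBSO)-7-((TBDPSO)methyl)-3-((PMBO)methyl)dodeca-2,6,10,11-tetraen-1-ol
Conditions: HF·pyridine, pyridine, THF, 0 °C
Reagents that add atoms: none
Why: selective desilylation, since buffered HF·pyridine should cleave the unhindered primary allylic TBS ether much faster than the secondary TBS and the primary TBDPS ethers.

Step 15
Reactants: 22 the C6 alcohol
Product: 23 (2E,6E,9R)-9-(TBSO)-7-((TBDPSO)methyl)-3-((PMBO)methyl)dodeca-2,6,10,11-tetraenal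
Conditions: Dess–Martin periodinane, NaHCO3, CH2Cl2, 0 °C
Reagents that add atoms: none
Why: Dess–Martin oxidation under buffered, non-basic conditions should give the enal without scrambling the C4=C5 geometry or touching the allene.

Step 16
Reactants: 23 the allenyl enal
Product: 26 8-(TBSO)-14-(TBDPSO)-15-(PMBO)germacra-1(10),4,11(13)-trien-6,12-olide (target configuration at C6 C7 C8), via nickelalactone 24 (not isolated), via hydroxy acid 25 (not isolated)
Conditions: Ni(cod)2 (1.5 equiv), DBU (10 equiv), CO2 (1 atm), THF, 0 °C, syringe-pump addition of 23 (final 2 mM); then 1 M HCl, 0 °C; then PPTS (cat.), CH2Cl2, rt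
Reagents that add atoms: carbon dioxide, O=C=O
Why: Proposed new method: zerovalent nickel ligated by DBU should couple CO2 oxidatively with the terminal C11=C13 π bond of the allene on the face anti to C8, forming the C11–C12 bond and the five-membered nickelalactone 24, a σ-allylnickel carboxylate with C8 cis to the CH2–Ni carbon (Z). This allyl unit then adds through its substituted γ-carbon C7 to the tethered enal carbonyl C6 in a closed six-membered chair-like array (10-exo-trig closure of the carbocycle), and acid work-up lactonises the cis hydroxy acid 25 (5-exo-trig) to the α-methylene-γ-butyrolactone. The closest known reaction type is the nickel-mediated carboxylation of terminal allenes with CO2 followed by allylation of an aldehyde, known between two molecules and for closure of five- and six-membered rings, together with the established allylmetal–aldehyde closure of ten-membered germacranolide rings; the new element is the ring size. C7 is controlled by the C8 stereocentre: with H-8 eclipsing the alkene to avoid A(1,3) strain against C13, the tether through C9 delivers the aldehyde to the face opposite the bulky silyloxy group. C6 is controlled by the chair transition state of the Z-allylnickel with the enal residue equatorial, which gives the syn adduct and hence the cis-fused lactone (6R,7R). The step needs regioselectivity (CO2 at the central allene carbon, C–C bond at C7, inherent to the oxanickelacycle), chemoselectivity (C6 is the only carbonyl, C14 and C15 are protected and the C8 silyl ether cannot lactonise) and cyclisation over oligomerisation (the two cis trisubstituted olefins fold the chain, supported by slow addition at high dilution).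

Step 17
Reactants: 26 the protected lactone
Product: 27 8-hydroxy-14-(TBDPSO)-15-(PMBO)germacra-1(10),4,11(13)-trien-6,12-olide
Conditions: HF (48 % aq.), MeCN, 0 °C → rt
Reagents that add atoms: none
Why: selective desilylation, since acidic fluoride should cleave the secondary TBS ether while the primary TBDPS ether, far more stable to acid, and the PMB ether survive.

Step 18
Reactants: 27 the C8 alcohol
Product: 28 8-(3-methylbutanoyloxy)-14-(TBDPSO)-15-(PMBO)germacra-1(10),4,11(13)-trien-6,12-olide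
Conditions: (iPrCH2CO)2O, DMAP (cat.), pyridine, CH2Cl2, 0 °C → rt
Reagents that add atoms: 3-methylbutanoic anhydride, CC(C)CC(=O)OC(=O)CC(C)C
Why: DMAP-catalysed acylation of the secondary C8 alcohol, carried out before C14 is unveiled so that no 8,14-lactol can form.

Step 19
Reactants: 28 the isovalerate
Product: 29 14-hydroxy-8-(3-methylbutanoyloxy)-15-(PMBO)germacra-1(10),4,11(13)-trien-6,12-olide
Conditions: HF·pyridine (excess), THF/pyridine, rt
Reagents that add atoms: none
Why: fluoride-mediated cleavage of the remaining silyl ether under mildly acidic conditions that the ester, the PMB ether and the α-methylene lactone should tolerate.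

Step 20
Reactants: 29 the C14 alcohol
Product: 30 8-(3-methylbutanoyloxy)-15-(PMBO)-14-oxogermacra-1(10),4,11(13)-trien-6,12-olide
Conditions: Dess–Martin periodinane, NaHCO3, CH2Cl2, 0 °C
Reagents that add atoms: none
Why: Dess–Martin oxidation of the only free (primary allylic) alcohol should give the C14 enal under buffered conditions.

Step 21
Reactants: 30 the PMB ether
Product: 31 (6R,7S,8R)-15-hydroxy-8-(3-methylbutanoyloxy)-14-oxogermacra-1(10),4,11(13)-trien-6,12-olide (CNP0345200.7)
Conditions: DDQ (1.2 equiv), CH2Cl2/H2O (pH 7), 0 °C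
Reagents that add atoms: none
Why: oxidative cleavage of the PMB ether by DDQ (hydride abstraction, then hydrolysis of the oxocarbenium ion) should release the C15 alcohol under neutral conditions compatible with the enal, the ester and the α-methylene lactone.

**Compound list**

1 | methyl 4-chloro-4-oxobutanoate | COC(=O)CCC(=O)Cl | starting material
2 | bis(trimethylsilyl)acetylene | C[Si](C)(C)C#C[Si](C)(C)C | starting material
3 | methyl 4-oxo-6-(trimethylsilyl)hex-5-ynoate | COC(=O)CCC(=O)C#C[Si](C)(C)C | intermediate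
4 | methyl (R)-4-hydroxy-6-(trimethylsilyl)hex-5-ynoate (not isolated) | COC(=O)CC[C@@H](O)C#C[Si](C)(C)C | intermediate
5 | (R)-5-((trimethylsilyl)ethynyl)dihydrofuran-2(3H)-one | O=C1CC[C@@H](O1)C#C[Si](C)(C)C | intermediate
6 | diethyl (R)-5-((trimethylsilyl)ethynyl)-4,5-dihydrofuran-2-yl phosphate (not isolated) | CCOP(=O)(OCC)OC1=CC[C@@H](O1)C#C[Si](C)(C)C | intermediate
7 | diethyl [(5R)-2-oxo-5-((trimethylsilyl)ethynyl)tetrahydrofuran-3-yl]phosphonate (mixture at C3) | CCOP(=O)(OCC)C1C[C@@H](OC1=O)C#C[Si](C)(C)C | intermediate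
8 | 2-butyne-1,4-diol | OCC#CCO | starting material
9 | 4-((4-methoxybenzyl)oxy)but-2-yn-1-ol | COc1ccc(COCC#CCO)cc1 | intermediate
10 | sodium cyclic alkenylalanate, five-membered O–Al–C4 ring (not isolated) | [Na+].COCCO[Al-]1(OCCOC)OC/C=C1/COCc1ccc(OC)cc1 | intermediate
11 | (Z)-3-iodo-4-((4-methoxybenzyl)oxy)but-2-en-1-ol | OC/C=C(/COCc1ccc(OC)cc1)I | intermediate
12 | (Z)-tert-butyl((3-iodo-4-((4-methoxybenzyl)oxy)but-2-en-1-yl)oxy)dimethylsilane | CC(C)(C)[Si](C)(C)OC/C=C(/COCc1ccc(OC)cc1)I | intermediate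
13 | allyl alcohol | C=CCO | starting material
14 | (E)-6-((tert-butyldimethylsilyl)oxy)-4-(((4-methoxybenzyl)oxy)methyl)hex-4-enal | O=CCC/C(COCc1ccc(OC)cc1)=C\CO[Si](C)(C)C(C)(C)C | intermediate
15 | (R,E)-3-[(E)-6-(TBSO)-4-((PMBO)methyl)hex-4-en-1-ylidene]-5-((trimethylsilyl)ethynyl)dihydrofuran-2(3H)-one | O=C1O[C@@H](C#C[Si](C)(C)C)C/C1=C\CC/C(COCc2ccc(OC)cc2)=C\CO[Si](C)(C)C(C)(C)C | intermediate
16 | (2E,6E)-8-(TBSO)-2-[(R)-2-hydroxy-4-(trimethylsilyl)but-3-yn-1-yl]-6-((PMBO)methyl)octa-2,6-dien-1-ol | OC/C(C[C@@H](O)C#C[Si](C)(C)C)=C/CC/C(COCc1ccc(OC)cc1)=C\CO[Si](C)(C)C(C)(C)C | intermediate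
17 | (3R,5E,9E)-11-(TBSO)-5-((TBDPSO)methyl)-9-((PMBO)methyl)-1-(trimethylsilyl)undeca-5,9-dien-1-yn-3-ol | CC(C)(C)[Si](c1ccccc1)(c1ccccc1)OC/C(C[C@@H](O)C#C[Si](C)(C)C)=C/CC/C(COCc1ccc(OC)cc1)=C\CO[Si](C)(C)C(C)(C)C | intermediate
18 | (3R,5E,9E)-3,11-bis(TBSO)-5-((TBDPSO)methyl)-9-((PMBO)methyl)-1-(trimethylsilyl)undeca-5,9-dien-1-yne | CC(C)(C)[Si](c1ccccc1)(c1ccccc1)OC/C(C[C@@H](O[Si](C)(C)C(C)(C)C)C#C[Si](C)(C)C)=C/CC/C(COCc1ccc(OC)cc1)=C\CO[Si](C)(C)C(C)(C)C | intermediate
19 | (3R,5E,9E)-3,11-bis(TBSO)-5-((TBDPSO)methyl)-9-((PMBO)methyl)undeca-5,9-dien-1-yne | CC(C)(C)[Si](c1ccccc1)(c1ccccc1)OC/C(C[C@@H](O[Si](C)(C)C(C)(C)C)C#C)=C/CC/C(COCc1ccc(OC)cc1)=C\CO[Si](C)(C)C(C)(C)C | intermediate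
20 | (4R,6E,10E)-N,N-dicyclohexyl-4,12-bis(TBSO)-6-((TBDPSO)methyl)-10-((PMBO)methyl)dodeca-6,10-dien-2-yn-1-amine (not isolated) | CC(C)(C)[Si](c1ccccc1)(c1ccccc1)OC/C(C[C@@H](O[Si](C)(C)C(C)(C)C)C#CCN(C1CCCCC1)C1CCCCC1)=C/CC/C(COCc1ccc(OC)cc1)=C\CO[Si](C)(C)C(C)(C)C | intermediate
21 | (4R,6E,10E)-4,12-bis(TBSO)-6-((TBDPSO)methyl)-10-((PMBO)methyl)dodeca-1,2,6,10-tetraene | CC(C)(C)[Si](c1ccccc1)(c1ccccc1)OC/C(C[C@@H](O[Si](C)(C)C(C)(C)C)C=C=C)=C/CC/C(COCc1ccc(OC)cc1)=C\CO[Si](C)(C)C(C)(C)C | intermediate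
22 | (2E,6E,9R)-9-(TBSO)-7-((TBDPSO)methyl)-3-((PMBO)methyl)dodeca-2,6,10,11-tetraen-1-ol | CC(C)(C)[Si](c1ccccc1)(c1ccccc1)OC/C(C[C@@H](O[Si](C)(C)C(C)(C)C)C=C=C)=C/CC/C(COCc1ccc(OC)cc1)=C\CO | intermediate
23 | (2E,6E,9R)-9-(TBSO)-7-((TBDPSO)methyl)-3-((PMBO)methyl)dodeca-2,6,10,11-tetraenal | CC(C)(C)[Si](c1ccccc1)(c1ccccc1)OC/C(C[C@@H](O[Si](C)(C)C(C)(C)C)C=C=C)=C/CC/C(COCc1ccc(OC)cc1)=C\C=O | intermediate
24 | five-membered nickelalactone from C11, C13 and CO2, Z at C11=C7, DBU ligands on nickel not drawn (not isolated) | O=C1O[Ni]C/C1=C\[C@H](O[Si](C)(C)C(C)(C)C)C/C(CO[Si](c2ccccc2)(c2ccccc2)C(C)(C)C)=C\CC/C(COCc2ccc(OC)cc2)=C\C=O | intermediate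
25 | 6-hydroxy-8-(TBSO)-14-(TBDPSO)-15-(PMBO)germacra-1(10),4,11(13)-trien-12-oic acid, target configuration at C6 C7 C8 (not isolated) | C=C(C(=O)O)[C@@H]1[C@H](O)/C=C(/COCc2ccc(OC)cc2)CC/C=C(/CO[Si](c2ccccc2)(c2ccccc2)C(C)(C)C)C[C@H]1O[Si](C)(C)C(C)(C)C | intermediate
26 | 8-(TBSO)-14-(TBDPSO)-15-(PMBO)germacra-1(10),4,11(13)-trien-6,12-olide, target configuration at C6 C7 C8 | C=C1C(=O)O[C@@H]2/C=C(/COCc3ccc(OC)cc3)CC/C=C(/CO[Si](c3ccccc3)(c3ccccc3)C(C)(C)C)C[C@@H](O[Si](C)(C)C(C)(C)C)[C@H]12 | intermediate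
27 | 8-hydroxy-14-(TBDPSO)-15-(PMBO)germacra-1(10),4,11(13)-trien-6,12-olide | C=C1C(=O)O[C@@H]2/C=C(/COCc3ccc(OC)cc3)CC/C=C(/CO[Si](c3ccccc3)(c3ccccc3)C(C)(C)C)C[C@@H](O)[C@H]12 | intermediate
28 | 8-(3-methylbutanoyloxy)-14-(TBDPSO)-15-(PMBO)germacra-1(10),4,11(13)-trien-6,12-olide | C=C1C(=O)O[C@@H]2/C=C(/COCc3ccc(OC)cc3)CC/C=C(/CO[Si](c3ccccc3)(c3ccccc3)C(C)(C)C)C[C@@H](OC(=O)CC(C)C)[C@H]12 | intermediate
29 | 14-hydroxy-8-(3-methylbutanoyloxy)-15-(PMBO)germacra-1(10),4,11(13)-trien-6,12-olide | C=C1C(=O)O[C@@H]2/C=C(/COCc3ccc(OC)cc3)CC/C=C(/CO)C[C@@H](OC(=O)CC(C)C)[C@H]12 | intermediate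
30 | 8-(3-methylbutanoyloxy)-15-(PMBO)-14-oxogermacra-1(10),4,11(13)-trien-6,12-olide | C=C1C(=O)O[C@@H]2/C=C(/COCc3ccc(OC)cc3)CC/C=C(/C=O)C[C@@H](OC(=O)CC(C)C)[C@H]12 | intermediate
31 | (6R,7S,8R)-15-hydroxy-8-(3-methylbutanoyloxy)-14-oxogermacra-1(10),4,11(13)-trien-6,12-olide (CNP0345200.7) | C=C1C(=O)O[C@@H]2/C=C(/CO)CC/C=C(/C=O)C[C@@H](OC(=O)CC(C)C)[C@H]12 | target

**Step count and risks**

Total steps: 21. Longest linear sequence: 18 steps (steps 4–7, then steps 8–21).

Steps most likely to fail: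

1. Step 16 (proposed new method). Intermolecular allylation and oligomerisation may outrun closure of the ten-membered ring. Facial selectivity at C7 and C6 may be poor. DBU may isomerise the enal geometry before ring closure. Zerovalent nickel may couple the allene and the enal directly without taking up CO2.
Fallback (known chemistry), setting out from alkyne 19 and returning at lactone 26: the alkyne is deprotonated and acylated (n-BuLi, ClCO2Me, THF, −78 °C) to methyl (4R,6E,10E)-4,12-bis(TBSO)-6-((TBDPSO)methyl)-10-((PMBO)methyl)dodeca-6,10-dien-2-ynoate F1. Syn-hydroalumination (iBu2AlH, HMPA, THF, 0 °C) and trapping of the α-aluminated enoate with formaldehyde should give the (Z)-2-(hydroxymethyl)enoate F2. Appel bromination (CBr4, PPh3) gives the 2-(bromomethyl)enoate F3. Selective desilylation at C6 (HF·pyridine, pyridine, THF, 0 °C) gives the bromo allylic alcohol F4, and Dess–Martin oxidation gives the bromo enal F5. Intramolecular Nozaki–Hiyama–Kishi-type allylation (CrCl2, THF/DMF, high dilution), the established way to close ten-membered germacranolide rings at C6–C7, gives the cyclic hydroxy ester F6, which is lactonised with TsOH (cat.) to 26.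

2. Step 13. Hydride transfer from the hindered Mannich base may stall at the propargylic amine, and the hot copper–amine medium may cost silyl groups.
Fallback, setting out from alkyne 19 and returning at allene 21: hydroxymethylation of the alkyne (n-BuLi, (CH2O)n, THF, −78 °C → rt) gives the propargylic alcohol (4R,6E,10E)-4,12-bis(TBSO)-6-((TBDPSO)methyl)-10-((PMBO)methyl)dodeca-6,10-dien-2-yn-1-ol F7. A Myers allene synthesis (2-nitrobenzenesulfonylhydrazide, PPh3, diethyl azodicarboxylate, THF, −15 °C → rt) then transposes the diazene to allene 21 below room temperature.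

3. Step 7. β-Hydride elimination toward the chain (dienol formation), palladium hydride chain-walking or erosion of the C4=C5 geometry may compete with formation of the 4-enal.
Fallback, setting out from vinyl iodide 12 and returning at aldehyde 14: Negishi coupling with BrZnCH2CH2CO2Et (Pd(PPh3)4, THF, rt → 50 °C) gives ethyl (E)-6-((tert-butyldimethylsilyl)oxy)-4-(((4-methoxybenzyl)oxy)methyl)hex-4-enoate F8, and partial reduction (iBu2AlH, 1.05 equiv, CH2Cl2, −78 °C) gives aldehyde 14.

**Further compounds**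

F1 | step 16 | methyl (4R,6E,10E)-4,12-bis(TBSO)-6-((TBDPSO)methyl)-10-((PMBO)methyl)dodeca-6,10-dien-2-ynoate | CC(C)(C)[Si](c1ccccc1)(c1ccccc1)OC/C(C[C@@H](O[Si](C)(C)C(C)(C)C)C#CC(=O)OC)=C/CC/C(COCc1ccc(OC)cc1)=C\CO[Si](C)(C)C(C)(C)C
F2 | step 16 | methyl (2Z,4R,6E,10E)-4,12-bis(TBSO)-2-(hydroxymethyl)-6-((TBDPSO)methyl)-10-((PMBO)methyl)dodeca-2,6,10-trienoate | CC(C)(C)[Si](c1ccccc1)(c1ccccc1)OC/C(C[C@@H](O[Si](C)(C)C(C)(C)C)/C=C(/CO)C(=O)OC)=C/CC/C(COCc1ccc(OC)cc1)=C\CO[Si](C)(C)C(C)(C)C
F3 | step 16 | methyl (2E,4R,6E,10E)-2-(bromomethyl)-4,12-bis(TBSO)-6-((TBDPSO)methyl)-10-((PMBO)methyl)dodeca-2,6,10-trienoate | CC(C)(C)[Si](c1ccccc1)(c1ccccc1)OC/C(C[C@@H](O[Si](C)(C)C(C)(C)C)/C=C(/CBr)C(=O)OC)=C/CC/C(COCc1ccc(OC)cc1)=C\CO[Si](C)(C)C(C)(C)C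
F4 | step 16 | methyl (2E,4R,6E,10E)-2-(bromomethyl)-12-hydroxy-4-(TBSO)-6-((TBDPSO)methyl)-10-((PMBO)methyl)dodeca-2,6,10-trienoate | CC(C)(C)[Si](c1ccccc1)(c1ccccc1)OC/C(C[C@@H](O[Si](C)(C)C(C)(C)C)/C=C(/CBr)C(=O)OC)=C/CC/C(COCc1ccc(OC)cc1)=C\CO
F5 | step 16 | methyl (2E,4R,6E,10E)-2-(bromomethyl)-12-oxo-4-(TBSO)-6-((TBDPSO)methyl)-10-((PMBO)methyl)dodeca-2,6,10-trienoate | CC(C)(C)[Si](c1ccccc1)(c1ccccc1)OC/C(C[C@@H](O[Si](C)(C)C(C)(C)C)/C=C(/CBr)C(=O)OC)=C/CC/C(COCc1ccc(OC)cc1)=C\C=O
F6 | step 16 | methyl 6-hydroxy-8-(TBSO)-14-(TBDPSO)-15-(PMBO)germacra-1(10),4,11(13)-trien-12-oate, target configuration at C6 C7 C8 | C=C(C(=O)OC)[C@@H]1[C@H](O)/C=C(/COCc2ccc(OC)cc2)CC/C=C(/CO[Si](c2ccccc2)(c2ccccc2)C(C)(C)C)C[C@H]1O[Si](C)(C)C(C)(C)C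
F7 | step 13 | (4R,6E,10E)-4,12-bis(TBSO)-6-((TBDPSO)methyl)-10-((PMBO)methyl)dodeca-6,10-dien-2-yn-1-ol | CC(C)(C)[Si](c1ccccc1)(c1ccccc1)OC/C(C[C@@H](O[Si](C)(C)C(C)(C)C)C#CCO)=C/CC/C(COCc1ccc(OC)cc1)=C\CO[Si](C)(C)C(C)(C)C
F8 | step 7 | ethyl (E)-6-((tert-butyldimethylsilyl)oxy)-4-(((4-methoxybenzyl)oxy)methyl)hex-4-enoate | CCOC(=O)CC/C(COCc1ccc(OC)cc1)=C\CO[Si](C)(C)C(C)(C)C
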